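**Retrosynthetic overview**

1. Numbering: ring carbons C1–C10, lactone carbons C11–C13 (C12 carbonyl, C13 exocyclic CH2), C14 = methyl on C10, C15 = methyl on C4. The last steps only adjust oxidation level: C3 ketone → (3S)-alcohol; C8 ketone (carried as a dithiane) → (8R)-alcohol → isobutyrate; methyl furanoside → α-methylene-γ-lactone.
2. Key disconnection C1–C2: in the ten-membered carbocycle the C3 carbonyl and the C10 tertiary carbinol form a γ-hydroxy ketone (O=C3–C2H2–C1H2–C10–OH). This is the retron of a C2 ketone enolate opening the CH2 terminus (C1) of a 2,2-disubstituted oxirane (C10–O–C1); one step closes the ring and frees the C10 hydroxyl with the oxirane's configuration.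
3. The open-chain precursor is made inert to base everywhere else: the lactone is carried as a furanoside acetal (ring O–C6–C7–C11–C12) and the C8 ketone as a 1,3-dithiane.
4. Its bonds: (Z)-C4=C5 by iodo-olefination of a C5 aldehyde, then C3/C2 by carbonylative methylation; C7–C8 by 1,4-addition of the dithiane anion to an (S)-butenolide (C7 trans to C6, C13 added in the same operation); C8–C9 by dithiane opening of (S)-2-methylglycidol trityl ether (source of C10).
5. Ring order: γ-lactone (chiral pool, masked as furanoside) → oxirane → ten-membered carbocycle (key step) → lactone restored.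

Key step: step 11

Remark: the acetal carbon C12 is carried as a mixture of epimers from step 5 to step 15, and the macrocyclic ketones may equilibrate with a C3/C10 hemiketal; they are drawn in the open form.

**Route**

Step 1
Reactants: 1 (S)-5-(hydroxymethyl)furan-2(5H)-one
Product: 2 (S)-5-[(tert-butyldiphenylsilyloxy)methyl]furan-2(5H)-one
Conditions: t-BuPh2SiCl, imidazole, DMF, 0 → 23 °C
Reagents that add atoms: tert-butyl(chloro)diphenylsilane, CC(C)(C)[Si](Cl)(c1ccccc1)c1ccccc1
Why: Standard silyl ether formation at the only hydroxyl; the C6 stereocentre comes from the chiral pool and the bulky silyloxymethyl group later shields one face of the butenolide.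

Step 2
Reactants: 3 (S)-2-methylglycidol
Product: 4 (R)-2-methyl-2-[(trityloxy)methyl]oxirane
Conditions: Ph3CCl, Et3N, DMAP (cat.), CH2Cl2, 0 → 23 °C
Reagents that add atoms: trityl chloride, ClC(c1ccccc1)(c1ccccc1)c1ccccc1
Why: Tritylation (SN1 etherification) of the primary alcohol gives a non-migrating, acid-labile ether and blocks Payne rearrangement; the stereocentre is not touched (its descriptor changes by priority only).

Step 3
Reactants: 5 1,3-dithiane; 4 (R)-2-methyl-2-[(trityloxy)methyl]oxirane
Product: 7 (R)-1-(1,3-dithian-2-yl)-2-methyl-3-(trityloxy)propan-2-ol, via 2-lithio-1,3-dithiane 6 (not isolated)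
Conditions: n-BuLi, THF, −30 °C; then 4, −30 → 0 °C; aq NH4Cl
Reagents that add atoms: none
Why: Corey–Seebach alkylation: lithiated dithiane 6 opens the 2,2-disubstituted oxirane by SN2 attack at its CH2 group (future C9), which forms C8–C9 and leaves the fully substituted C10 stereocentre unchanged.

Step 4
Reactants: 7 (R)-1-(1,3-dithian-2-yl)-2-methyl-3-(trityloxy)propan-2-ol; 2 (S)-5-[(tert-butyldiphenylsilyloxy)methyl]furan-2(5H)-one
Product: 10 (4S,5S)-5-[(tert-butyldiphenylsilyloxy)methyl]-4-{2-[(R)-2-hydroxy-2-methyl-3-(trityloxy)propyl]-1,3-dithian-2-yl}-3-methylenedihydrofuran-2(3H)-one, via dilithium enolate 8 (not isolated), via Mannich base 9 (not isolated)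
Conditions: n-BuLi (2.1 equiv), THF, −30 °C; HMPA, −78 °C; then 2; then CH2=NMe2+ I−, −78 → 0 °C; aq NH4Cl; crude material: MeI, MeOH, 23 °C; then aq NaHCO3, CH2Cl2
Reagents that add atoms: N,N-dimethylmethyleneiminium iodide, C=[N+](C)C.[I-]
Why: Tandem conjugate addition and Eschenmoser methylenation: after O- and C-deprotonation of 7 the dithiane carbon adds 1,4 (HMPA) to butenolide 2 anti to its silyloxymethyl group, which sets C7 trans to C6, and enolate 8 is aminomethylated to 9, which after N-methylation loses trimethylamine (E1cB) to give the exocyclic methylene C13.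

Step 5
Reactants: 10 the trans α-methylene lactone
Product: 12 methyl furanoside diol (lactone carbonyl replaced by CH(OMe); free C1–OH and C10–OH; TBDPS ether and dithiane kept), via lactol 11 (not isolated)
Conditions: i-Bu2AlH, CH2Cl2, −78 °C; aq KNaC4H4O6 (potassium sodium tartrate); then 10-camphorsulfonic acid (cat.), MeOH, 0 → 23 °C
Reagents that add atoms: methanol, CO
Why: Partial i-Bu2AlH reduction of the lactone to lactol 11 followed by Fischer-type acetalisation in acidic methanol, which also solvolyses the trityl ether; the lactone is thereby masked as a base-stable furanoside without acidic hydrogens or acceptor reactivity, while the TBDPS ether and the dithiane should survive.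

Step 6
Reactants: 12 methyl furanoside diol
Product: 13 oxirane (C10–O–C1 closed to an (R)-2-methyloxiran-2-yl group)
Conditions: NaH, 1-tosylimidazole, THF, 0 → 23 °C
Reagents that add atoms: none
Why: One-pot sulfonylation of the primary C1 hydroxyl and intramolecular Williamson etherification (3-exo-tet) by the C10 alkoxide closes the oxirane; C10 is not a reacting centre and keeps its configuration.

Step 7
Reactants: 13 oxirane
Product: 14 primary alcohol (free C5–OH)
Conditions: Bu4NF, THF, 0 → 23 °C; aq NH4Cl
Reagents that add atoms: none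
Why: Fluoride-mediated desilylation frees the C5 hydroxyl; oxirane, acetal and dithiane are inert to Bu4NF.

Step 8
Reactants: 14 primary alcohol
Product: 15 aldehyde (C5 = CHO)
Conditions: Dess–Martin periodinane, pyridine, CH2Cl2, 0 → 23 °C
Reagents that add atoms: none
Why: Dess–Martin oxidation under pyridine-buffered, non-epimerising conditions gives the α-alkoxy aldehyde without touching the dithiane sulfur, the oxirane or the acetal.

Step 9
Reactants: 15 aldehyde
Product: 16 (Z)-vinyl iodide (C6–CH=C(CH3)I, iodine cis to C6)
Conditions: EtPPh3I, NaN(SiMe3)2, THF, 23 °C; I2, −78 °C; NaN(SiMe3)2, −20 °C; then 15, −78 → −20 °C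
Reagents that add atoms: ethyltriphenylphosphonium iodide, CC[P+](c1ccccc1)(c1ccccc1)c1ccccc1.[I-]; iodine, II
Why: Stork–Zhao olefination: the non-stabilised α-iodo ylide reacts under kinetic control to give the trisubstituted vinyl iodide with iodine cis to C6, which fixes the later (4Z) geometry and brings in C4 and C15.

Step 10
Reactants: 16 (Z)-vinyl iodide
Product: 17 (Z)-methyl enone (C6–CH=C(CH3)–C(=O)CH3, acetyl cis to C6)
Conditions: CO (3 atm), Me4Sn, Pd2(dba)3 (cat.), AsPh3 (cat.), NMP, 50 °C
Reagents that add atoms: carbon monoxide, [C-]#[O+]; tetramethylstannane, C[Sn](C)(C)C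
Why: Carbonylative Stille coupling (oxidative addition, CO insertion, methyl transfer from tin, reductive elimination) proceeds with retention of alkene geometry and, being neutral, should leave oxirane, acetal and dithiane intact while adding C3 and C2 as the acetyl group cis to C6.

Step 11
Reactants: 17 (Z)-methyl enone
Product: 19 macrocyclic hydroxy ketone (ten-membered ring C1–C10; C3 ketone; (4Z)-alkene; (10S) tertiary alcohol; C8 spiro-dithiane; fused methyl furanoside), via lithium dienolate 18 (not isolated)
Conditions: LiN(SiMe3)2 (1.1 equiv), THF, −78 °C, 0.002 M; then LiClO4 (3 equiv), −78 → 23 °C; aq NH4Cl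
Reagents that add atoms: none
Why: Proposed new method: LiN(SiMe3)2 removes a proton from the C2 methyl group (the kinetically preferred α′ site of the enone) to give cross-conjugated dienolate 18, whose C2 attacks the unsubstituted oxirane carbon C1 from the backside while Li+ (LiClO4) assists C1–O cleavage, so that C1–C2 is formed and the C10 tertiary alkoxide is released. The closest known reactions are the metal-salt-promoted intermolecular opening of epoxides by ketone lithium enolates to γ-hydroxy ketones and the closure of ten-membered germacrane rings by sulfur-stabilised carbanions attacking remote epoxides; a ketone enolate has not been used for such a medium-ring closure. The ten-membered carbocycle closes in the 10-endo-tet mode (both oxirane carbons become ring members), and the competing 9-exo attack is blocked because C10 is fully substituted. No new stereocentre is formed: C10 keeps the configuration of the oxirane (from (S)-2-methylglycidol) because only C1 is attacked, and C6 and C7 are not touched. The step needs site-selective enolisation, C- over O-alkylation and ring closure over oligomerisation; these are secured by a substrate in which the lactone is a furanoside acetal and the C8 ketone a dithiane, so that the C2 methyl is the only acidic site and the oxirane the only electrophile, by the turn imposed by the (Z)-alkene, the trans-disubstituted furanoside and the quaternary dithiane carbon (Thorpe–Ingold effect), and by high dilution.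

Step 12
Reactants: 19 macrocyclic hydroxy ketone
Product: 20 diketone (C8 ketone unmasked)
Conditions: PhI(OCOCF3)2, MeCN/H2O (9:1), 0 °C, 10 min; aq NaHCO3
Reagents that add atoms: water, O
Why: Oxidative dithioacetal hydrolysis with a hypervalent iodine reagent (S-activation, then attack of water) unmasks the C8 ketone within minutes at 0 °C; the short, cold reaction and bicarbonate quench are meant to avoid enolisation towards C7 and loss of the acetal.

Step 13
Reactants: 20 diketone
Product: 21 anti-1,3-diol ((8R)-alcohol)
Conditions: Me4NBH(OAc)3, MeCN/AcOH (1:1), −30 °C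
Reagents that add atoms: none
Why: Evans–Saksena reduction: the acetoxyborohydride exchanges onto the C10 hydroxyl and delivers hydride internally through a chair-like six-membered transition state (C1 equatorial, C14 axial), which should give the 1,3-anti diol, that is (8R), while the C3 enone, lacking a β-hydroxyl, is not reduced.

Step 14
Reactants: 21 anti-1,3-diol
Product: 22 C8 isobutyrate
Conditions: (i-PrCO)2O, Et3N, DMAP (cat.), CH2Cl2, 0 → 23 °C
Reagents that add atoms: isobutyric anhydride, CC(C)C(=O)OC(=O)C(C)C
Why: DMAP-catalysed acylation is selective for the secondary C8 hydroxyl because the only other hydroxyl (C10) is tertiary.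

Step 15
Reactants: 22 C8 isobutyrate
Product: 24 (4Z)-10-hydroxy-8-(isobutyryloxy)-3-oxogermacra-4,11(13)-dien-12,6-olide, via lactol 23 (not isolated)
Conditions: AcOH/THF/H2O (3:1:1), 35 °C; then MnO2, CH2Cl2, 23 °C
Reagents that add atoms: water, O
Why: Mild acid hydrolysis of the allylic methyl acetal to lactol 23 and MnO2 oxidation of this allylic hemiacetal restore the α-methylene-γ-lactone; the tertiary C10 hydroxyl, the ester and the enone are not oxidisable under these conditions.

Step 16
Reactants: 24 the 3-oxo lactone
Product: 25 (3S,6R,7R,8R,10S,4Z)-3,10-dihydroxy-8-(isobutyryloxy)germacra-4,11(13)-dien-12,6-olide (target)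
Conditions: (R)-Me-CBS oxazaborolidine ((R)-1-methyl-3,3-diphenyltetrahydro-1H,3H-pyrrolo[1,2-c][1,3,2]oxazaborole, 0.5 equiv), catecholborane, toluene, −78 → −40 °C; aq NaHCO3
Reagents that add atoms: none
Why: Corey–Bakshi–Shibata reduction: with the alkenyl carbon C4 as the large and C2H2 as the small ketone substituent the (R)-catalyst should deliver hydride to the face that gives the (3S)-alcohol, and 1,2-reduction by catecholborane at low temperature spares the lactone, the ester and the exocyclic methylene.

**Compound list**

1 | (S)-5-(hydroxymethyl)furan-2(5H)-one | O=C1O[C@H](CO)C=C1 | starting material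
2 | (S)-5-[(tert-butyldiphenylsilyloxy)methyl]furan-2(5H)-one | O=C1O[C@H](CO[Si](c2ccccc2)(c2ccccc2)C(C)(C)C)C=C1 | intermediate
3 | (S)-2-methylglycidol, (S)-(2-methyloxiran-2-yl)methanol | OC[C@]1(C)OC1 | starting material
4 | (R)-2-methyl-2-[(trityloxy)methyl]oxirane | c1ccccc1C(c1ccccc1)(c1ccccc1)OC[C@]1(C)OC1 | intermediate
5 | 1,3-dithiane | C1CSCSC1 | starting material
6 | 2-lithio-1,3-dithiane | [Li]C1SCCCS1 | intermediate (not isolated)
7 | (R)-1-(1,3-dithian-2-yl)-2-methyl-3-(trityloxy)propan-2-ol | c1ccccc1C(c1ccccc1)(c1ccccc1)OC[C@](C)(O)CC1SCCCS1 | intermediate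
8 | dilithium enolate: C10 lithium alkoxide and lactone lithium enolate of the 1,4-adduct of 7 to 2 | [Li]OC1=C[C@H](C3(C[C@@](C)(O[Li])COC(c4ccccc4)(c4ccccc4)c4ccccc4)SCCCS3)[C@@H](CO[Si](c3ccccc3)(c3ccccc3)C(C)(C)C)O1 | intermediate (not isolated)
9 | Mannich base: the lactone of 10 with CH–CH2NMe2 in place of C=CH2 (C11 configuration immaterial) | CN(C)CC1C(=O)O[C@H](CO[Si](c2ccccc2)(c2ccccc2)C(C)(C)C)[C@H]1C3(C[C@@](C)(O)COC(c4ccccc4)(c4ccccc4)c4ccccc4)SCCCS3 | intermediate (not isolated)
10 | (4S,5S)-5-[(tert-butyldiphenylsilyloxy)methyl]-4-{2-[(R)-2-hydroxy-2-methyl-3-(trityloxy)propyl]-1,3-dithian-2-yl}-3-methylenedihydrofuran-2(3H)-one (6,7-trans lactone) | C=C1C(=O)O[C@H](CO[Si](c2ccccc2)(c2ccccc2)C(C)(C)C)[C@H]1C3(C[C@@](C)(O)COC(c4ccccc4)(c4ccccc4)c4ccccc4)SCCCS3 | intermediate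
11 | lactol of 10: 2-hydroxy-3-methylenetetrahydrofuran (C12 epimers), other groups as in 10 | C=C1C(O)O[C@H](CO[Si](c2ccccc2)(c2ccccc2)C(C)(C)C)[C@H]1C3(C[C@@](C)(O)COC(c4ccccc4)(c4ccccc4)c4ccccc4)SCCCS3 | intermediate (not isolated)
12 | methyl furanoside diol: 2-methoxy-3-methylenetetrahydrofuran (C12 epimers) with C5H2OTBDPS on C6 and on C7 the dithiane bearing CH2–C(CH3)(OH)–CH2OH; C6, C7, C10 as in 10 | C=C1C(OC)O[C@H](CO[Si](c2ccccc2)(c2ccccc2)C(C)(C)C)[C@H]1C3(C[C@@](C)(O)CO)SCCCS3 | intermediate
13 | oxirane: as 12 with the diol closed to an (R)-2-methyloxiran-2-yl group (C10–O–C1) | C=C1C(OC)O[C@H](CO[Si](c2ccccc2)(c2ccccc2)C(C)(C)C)[C@H]1C3(C[C@]4(C)CO4)SCCCS3 | intermediate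
14 | primary alcohol: as 13 with free C5–OH | C=C1C(OC)O[C@H](CO)[C@H]1C3(C[C@]4(C)CO4)SCCCS3 | intermediate
15 | aldehyde: as 14 with C5 = CHO | C=C1C(OC)O[C@H](C=O)[C@H]1C3(C[C@]4(C)CO4)SCCCS3 | intermediate
16 | (Z)-vinyl iodide: C6–CH=C(CH3)I with iodine cis to C6 | C=C1C(OC)O[C@H](/C=C(/C)I)[C@H]1C3(C[C@]4(C)CO4)SCCCS3 | intermediate
17 | (Z)-methyl enone: C6–CH=C(CH3)–C(=O)CH3 with acetyl cis to C6 | C=C1C(OC)O[C@H](/C=C(/C)C(C)=O)[C@H]1C3(C[C@]4(C)CO4)SCCCS3 | intermediate
18 | lithium dienolate of 17 (C2=C3–OLi, cross-conjugated) | C=C1C(OC)O[C@H](/C=C(/C)C(=C)O[Li])[C@H]1C3(C[C@]4(C)CO4)SCCCS3 | intermediate (not isolated)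
19 | macrocyclic hydroxy ketone: ten-membered carbocycle C1–C10 with C3 ketone, (4Z)-alkene, (10S)-hydroxyl and C14 methyl on C10, C8 spiro-1,3-dithiane, and the 2-methoxy-3-methylenetetrahydrofuran fused at C6 (O)/C7 (C6, C7 as in 25; C12 epimers) | C=C1C(OC)O[C@@H]2/C=C(/C)C(=O)CC[C@](C)(O)CC3(SCCCS3)[C@@H]12 | intermediate
20 | diketone: as 19 with C8 = ketone | C=C1C(OC)O[C@@H]2/C=C(/C)C(=O)CC[C@](C)(O)CC(=O)[C@@H]12 | intermediate
21 | anti-1,3-diol: as 20 with (8R)-hydroxyl | C=C1C(OC)O[C@@H]2/C=C(/C)C(=O)CC[C@](C)(O)C[C@@H](O)[C@@H]12 | intermediate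
22 | C8 isobutyrate of 21 | C=C1C(OC)O[C@@H]2/C=C(/C)C(=O)CC[C@](C)(O)C[C@@H](OC(=O)C(C)C)[C@@H]12 | intermediate
23 | lactol of 22 (C12–OH in place of C12–OMe; C12 epimers) | C=C1C(O)O[C@@H]2/C=C(/C)C(=O)CC[C@](C)(O)C[C@@H](OC(=O)C(C)C)[C@@H]12 | intermediate (not isolated)
24 | (4Z)-10-hydroxy-8-(isobutyryloxy)-3-oxogermacra-4,11(13)-dien-12,6-olide, stereocentres C6, C7, C8, C10 as in 25 | C=C1C(=O)O[C@@H]2/C=C(/C)C(=O)CC[C@](C)(O)C[C@@H](OC(=O)C(C)C)[C@@H]12 | intermediate
25 | (3S,6R,7R,8R,10S,4Z)-3,10-dihydroxy-8-(isobutyryloxy)germacra-4,11(13)-dien-12,6-olide (CNP0163972.1) | C=C1C(=O)O[C@@H]2/C=C(/C)[C@@H](O)CC[C@](C)(O)C[C@@H](OC(=O)C(C)C)[C@@H]12 | target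

**Step count and risks**

Total steps: 16. Longest linear sequence: 15 steps (3 → 25, steps 2 to 16).

Steps most likely to fail:

1. Step 11 (key step, proposed new method). The ten-membered ring may close more slowly than intermolecular epoxide opening (oligomers) or than proton transfer that moves the enolate to C6, which would erode the C6 centre and the alkene geometry. The fallback uses known reaction types and still closes the ring at C1–C2. It sets out from vinyl iodide 16: excess dimethylsulfonium methylide (Me3SI, n-BuLi, THF, −10 → 23 °C) should convert the oxirane by one-carbon homologation into the tertiary allylic alcohol F1. Carbonylative Stille coupling with Bu3SnCH=CH2 (CO, Pd2(dba)3, AsPh3, NMP) should then give the divinyl ketone F2. Ring-closing metathesis of the two terminal vinyl groups (second-generation Hoveyda–Grubbs catalyst, toluene, 80 °C, high dilution) should give the macrocyclic cross-conjugated dienone F3 with loss of ethylene. Conjugate reduction of its less substituted C1=C2 enone bond with [(Ph3P)CuH]6 comes back to the route at 19.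

2. Step 13. The macrocycle, or partial C3/C10 hemiketal formation that ties up the directing hydroxyl, may prevent the chair-like internal hydride delivery, so that hydride arrives from the wrong face of the C8 ketone. The fallback sets out from 20 and uses chelation-controlled external hydride delivery instead (Narasaka–Prasad reduction: Et2BOMe, NaBH4, THF/MeOH, −78 °C), which should give the 1,3-syn diol F4. Mitsunobu esterification of F4 with isobutyric acid (PPh3, DIAD, toluene, 0 °C) inverts C8 and installs the ester in one operation, coming back to the route at 22 (step 14 is then not needed).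

3. Step 16. The facial selectivity may be dictated by the macrocycle and not by the catalyst. The fallback sets out from 24 and gives up reagent control: Luche reduction (NaBH4, CeCl3·7H2O, MeOH, −78 °C) should deliver hydride from the peripheral face. If this gives the C3-epimeric alcohol F5, Mitsunobu inversion with formic acid (PPh3, DIAD, THF, 0 °C) should give the (3S)-formate F6, and mild solvolysis (KHCO3, MeOH/H2O, 0 °C) comes back to the route at 25.

Further compounds
F1 | step 11 | tertiary allylic alcohol: as 16 with the oxirane replaced by C(CH3)(OH)–CH=CH2 | C=C1C(OC)O[C@H](/C=C(/C)I)[C@H]1C3(C[C@@](C)(O)C=C)SCCCS3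
F2 | step 11 | divinyl ketone: as F1 with iodine replaced by C(=O)–CH=CH2 (cis to C6) | C=C1C(OC)O[C@H](/C=C(/C)C(=O)C=C)[C@H]1C3(C[C@@](C)(O)C=C)SCCCS3
F3 | step 11 | macrocyclic dienone: 1,2-didehydro derivative of 19 (C1=C2 geometry immaterial) | C=C1C(OC)O[C@@H]2/C=C(/C)C(=O)C=C[C@](C)(O)CC3(SCCCS3)[C@@H]12
F4 | step 13 | syn-1,3-diol: C8 epimer of 21 | C=C1C(OC)O[C@@H]2/C=C(/C)C(=O)CC[C@](C)(O)C[C@H](O)[C@@H]12
F5 | step 16 | C3 epimer of 25 | C=C1C(=O)O[C@@H]2/C=C(/C)[C@H](O)CC[C@](C)(O)C[C@@H](OC(=O)C(C)C)[C@@H]12
F6 | step 16 | 3-O-formate of 25 | C=C1C(=O)O[C@@H]2/C=C(/C)[C@@H](OC=O)CC[C@](C)(O)C[C@@H](OC(=O)C(C)C)[C@@H]12
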